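# Abruquinone B by squarate benzannulation and phenoxide ring closure

Numbering used throughout: chroman atoms O1, C2, C3, C4, C4a, C5–C8, C8a; quinone ring B atoms C1'–C6' (C1' bonded to C3).

## Analysis of the target

Abruquinone B is an isoflavan-quinone: a chroman (benzo ring A fused to the dihydropyran ring C) that carries a 2,3-dimethoxy-1,4-benzoquinone (ring B) at C3. Ring A bears four contiguous oxygens, the ring oxygen O1 on C8a and methoxy groups on C8, C7 and C6, and only C5 is unsubstituted. The single stereocentre is C3 (S); it lies between two CH2 groups and the quinone, has no heteroatom neighbour, and nothing else in the molecule can relay its configuration. The quinone is the sensitive part: it is electrophilic, its methoxy groups are vinylogous esters, it does not survive hydride or organometallic reagents, and the C3–H next to it can exchange under base through a quinone-methide tautomer, so the quinone must appear last and under neutral conditions. The difficulties are a 1,2,3,4-tetraoxygenated benzene ring that must be made without regiochemical ambiguity, two electron-rich rings of which only ring B may be oxidised, and the isolated stereocentre. The route rests on the fact that C8a, C8, C7 and C6 of ring A, with their four oxygens, correspond one to one to the four oxygen-bearing carbons of a cyclobutenone made from a squaric ester, so that only C5–H and C4a must be supplied, by a two-carbon alkenyl unit.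

## Retrosynthetic reasoning

**Quinone last (28 to 27 to 26).** Target 28 is the oxidation product of hydroquinone 27, and 27 is stored as its bis(benzyl ether) 26. No skeletal bond is cut. The gain is that all bond construction is done on an arene that tolerates base, heat and nucleophiles. Rings A and B also stay distinguishable: ring A carries only methyl ethers, so hydrogenolysis frees exactly the two oxygens that become carbonyl groups, and a mild neutral oxidant then acts on ring B alone.

**Rings A and C together (26 to 22).** In 26 two bonds are cut at once, O1–C2 of ring C and C4a–C8a of ring A. Cutting ring A there, and folding C8a–C8–C7–C6 back into a four-membered ring, turns the tetraoxygenated benzene into the 4-alkenyl-2,3,4-trimethoxycyclobutenone 22. In 22, C8a is the carbonyl carbon, C8 and C7 are the enol-ether carbons, C6 is the ring carbon bearing methoxy and alkenyl, and C5 and C4a are the alkene carbons. The forward reaction must open the four-membered ring by heat, close the six-membered ring through ketene 23, dienone 24 and phenol 25, and let the new phenol oxygen displace the primary sulfonate in the same flask. The gain is that no benzene ring has to be oxygenated regioselectively, and the phenol that attacks C2 is created exactly where it is needed.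

**The side-chain alkene (22 to 16 + 21).** 22 is cut at its E-disubstituted C=C bond, giving terminal alkene 16 and vinylcyclobutenone 21 as cross-metathesis partners. The bond between the alkene and the four-membered ring was not chosen, because it would need an alkenyllithium in a molecule that already holds the sulfonate. That would cost a protection, a hydrometalation, a deprotection and a late sulfonylation. With the metathesis cut both partners carry their functional groups in final form, and the union is neutral and runs far below the temperature at which 22 rearranges.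

**The cyclobutenone (21 to 17 + 18).** 21 is cut at the vinyl–ring bond and at the O–CH3 bond of its tertiary ether. Dimethyl squarate 17 takes up vinyllithium 19, made from vinyl bromide 18, at one carbonyl group, and alkoxide 20 is methylated in the same flask. Three of the four ring A oxygens and all their carbons therefore come from 17 in one operation.

**The stereocentre (16 to 15 to 14 to 11 + 12).** Mesylate 16 comes from alcohol 15, and 15 from imide 14 by reduction. 14 is cut at the C3–C4 bond: enolate 13 of arylacetyl imide 11 is alkylated with allyl iodide 12. C3 is set here because this is the one stage at which it carries a carbonyl group that can hold an auxiliary. The carbonyl is then reduced to the CH2–O that becomes C2, and the enolisable position is never used again. Auxiliary 9 makes any minor isomer a separable diastereomer.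

**The ring B fragment (11 to 8 + 9; 8 to 7 to 5 + 6; 5 to 4 to 2 to 1).** Imide 11 is the N-acyl derivative of oxazolidinone 9 with acid 8, formed through anhydride 10. 8 is the hydrolysis product of ester 7, which is cut at the aryl–CH2 bond into aryl bromide 5 and zinc enolate 6. 5 arises from the symmetric tetraether 4, whose two free positions are equivalent, so the carbon chain is placed without any directing-group problem. 4 is the dibenzyl ether of hydroquinone 3, the reduction product of quinone 2. 2 is made by para-oxidation of phenol 1, whose two methoxy groups are those of the final quinone.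

## Alternatives that were turned down

**Alternative 1: quinone–chromene annulation through a pterocarpan.**
- Disconnection: the C3–C1' bond and, temporarily, a bond from C4 to the oxygen on C2', so the isoflavan is treated as a reductively opened pterocarpan.
- Forward key step: 6,7,8-trimethoxy-2H-chromene A1 and 2,3-dimethoxy-1,4-benzoquinone A2, which is the same compound as 2, are combined under a tetravalent titanium Lewis acid (TiCl4/Ti(OiPr)4) carrying a chiral tartrate-derived diolate. The styrene-like C3=C4 bond of A1 attacks the quinone, the benzylic cation at C4 is captured by the quinone oxygen, and the cis-fused pterocarpan (6aS,11aS)-8-hydroxy-2,3,4,9,10-pentamethoxypterocarpan A3 results. Hydrogenolysis of the benzylic C–O bond of A3 would give 27 directly, and oxidation the target.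
- For: it is by far the shortest plan, it is convergent, it needs no protecting groups, and ring B arrives in its final oxidation pattern.
- Against: A2 is a double vinylogous ester, a weak electrophile with two equivalent binding sites for titanium, whereas this annulation depends on one defined bidentate complex. A1 is a very electron-rich, acid-sensitive alkene that can oligomerise under the Lewis acid. (2+2) and (5+2) adducts compete with the formation of A3. The enantioselectivity depends on a stoichiometric chiral reagent, with no diastereomeric intermediate at which to upgrade it. Ring A of A1 must still be made from a tetraoxygenated arene.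
- Comparison: on step count this alternative is clearly stronger. The chosen route offers instead an absolute configuration fixed by a covalently bound auxiliary, and a ring A whose oxygen pattern is fixed by construction.

**Alternative 2: conjunctive coupling across a vinylboron unit.**
- Disconnection: both C3–C1' and C4–C4a, with a two-carbon vinylboron linchpin between the two aryl rings.
- Forward key step: bromide 5 is lithiated and added to 4,4,5,5-tetramethyl-2-vinyl-1,3,2-dioxaborolane A4. The boronate formed from A4 is then exposed to Pd(OAc)2 with a chiral ferrocenyl bisphosphine and to 2-(methoxymethoxy)-3,4,5-trimethoxyphenyl trifluoromethanesulfonate A5, which trigger 1,2-aryl migration from boron to carbon and reductive elimination. The product is the secondary boronic ester 2-{(1S)-1-[2,5-bis(benzyloxy)-3,4-dimethoxyphenyl]-2-[2-(methoxymethoxy)-3,4,5-trimethoxyphenyl]ethyl}-4,4,5,5-tetramethyl-1,3,2-dioxaborolane A6. One-carbon homologation of the C–B bond of A6, oxidation, acetal removal and etherification would then lead to 26.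
- For: the stereocentre is set catalytically, three components are joined in one step, and the plan shares bromide 5 with the chosen route.
- Against: the migrating aryl group has an ortho benzyloxy group and the triflate A5 an ortho acetal, and both are very electron-rich. In this regime oxidative addition is slow, direct aryl–aryl coupling competes, and the selectivity of the ligand is least predictable. A5 itself demands the regioselective tetraoxygenation of a benzene ring that the squarate route avoids. Four further operations are needed after A6 before ring C exists.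
- Comparison: the step count is about equal or slightly lower, and it is better in using no stoichiometric auxiliary. The chosen route offers stereocontrol that does not depend on a ligand meeting two hindered partners, and it forms rings A and C in one flask.

**Alternative 3: the squarate used for ring B instead of ring A.**
- Disconnection: ring B is unravelled at C5'–C6' to a squaric ester and a 1,1-disubstituted vinyl group on C3 of a finished chroman.
- Forward key step: the α-lithiated vinyl group on C3 of a preformed, enantiopure ring A–C unit adds to dimethyl squarate 17, giving 4-hydroxy-2,3-dimethoxy-4-{1-[(3S)-6,7,8-trimethoxychroman-3-yl]ethenyl}cyclobut-2-en-1-one A7. Thermolysis opens A7 to a dienylketene that closes between the ketene carbon and the vinyl CH2, giving (3S)-3-(2,5-dihydroxy-3,4-dimethoxyphenyl)-6,7,8-trimethoxychroman A8, which is identical with 27. One oxidation of A8 then gives the target.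
- For: the squarate maps exactly onto the dimethoxyquinone. Ring B needs no protecting groups and no O-methylation, and A8 is one step from the target.
- Against: the harder ring, ring A with four adjacent oxygens, must then be built by classical arene chemistry. The route to A7 needs an enantiopure chroman whose stereocentre sits next to the carbon that must become a vinyl anion. The usual precursor, a methyl ketone at C3, is epimerisable at exactly that centre. The branched vinyllithium is also hindered.
- Comparison: the end game is shorter than that of the chosen route. The chosen route uses the squarate where the regiochemical problem is hardest, keeps the stereocentre remote from every reacting centre, and obtains ring B from phenol 1 in three steps.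

Key step: step 12

Remark: 21 is used as the racemate and 22 as a mixture of both configurations at ring carbon C4 of the cyclobutenone, because this carbon becomes the aromatic C6 in step 12; zinc reagent 6 is taken as its commercial solution.

## Route

**Step 1**  
Reactants: 1 2,3-dimethoxyphenol  
Product: 2 2,3-dimethoxy-1,4-benzoquinone  
Conditions: ON(SO3K)2 (2.2 equiv), KH2PO4, H2O/acetone, 0 °C to rt  
Reagents that add atoms: potassium nitrosodisulfonate, `[K+].[K+].[O]N(S(=O)(=O)[O-])S(=O)(=O)[O-]`  
Why: Teuber oxidation; the nitroxyl radical removes the phenolic hydrogen and a second equivalent couples at the free para position, so the para-quinone should form in preference to the ortho-quinone.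

**Step 2**  
Reactants: 2 2,3-dimethoxy-1,4-benzoquinone  
Product: 4 1,4-bis(benzyloxy)-2,3-dimethoxybenzene, via hydroquinone 3 (not isolated)  
Conditions: Na2S2O4, EtOAc/H2O, rt; organic layer dried and concentrated under argon; then BnBr, K2CO3, DMF, 60 °C  
Reagents that add atoms: benzyl bromide, `BrCc1ccccc1`  
Why: Dithionite reduction followed by Williamson etherification; reducing before any base is present protects the vinylogous-ester methoxy groups of the quinone, and exclusion of air prevents reoxidation of 3.

**Step 3**  
Reactants: 4 1,4-bis(benzyloxy)-2,3-dimethoxybenzene  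
Product: 5 1,4-bis(benzyloxy)-5-bromo-2,3-dimethoxybenzene  
Conditions: NBS (1.0 equiv), MeCN, 0 °C, dark  
Reagents that add atoms: N-bromosuccinimide, `O=C1CCC(=O)N1Br`  
Why: Electrophilic aromatic bromination; the two free positions of 4 are equivalent by symmetry, and one equivalent of NBS in a polar solvent without light favours ionic monobromination of the ring over benzylic bromination.

**Step 4**  
Reactants: 5 1,4-bis(benzyloxy)-5-bromo-2,3-dimethoxybenzene; 6 (2-ethoxy-2-oxoethyl)zinc bromide  
Product: 7 ethyl 2-[2,5-bis(benzyloxy)-3,4-dimethoxyphenyl]acetate  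
Conditions: Pd2(dba)3 (2.5 mol %), XPhos (6 mol %), THF, 65 °C  
Reagents that add atoms: none  
Why: Negishi-type coupling of a Reformatsky reagent with an aryl bromide; zerovalent palladium with a bulky biarylphosphine should insert into the electron-rich, ortho-substituted C–Br bond, and the neutral zinc enolate avoids Claisen condensation.

**Step 5**  
Reactants: 7 ethyl 2-[2,5-bis(benzyloxy)-3,4-dimethoxyphenyl]acetate  
Product: 8 2-[2,5-bis(benzyloxy)-3,4-dimethoxyphenyl]acetic acid  
Conditions: LiOH, THF/MeOH/H2O, rt; then 1 M HCl  
Reagents that add atoms: lithium hydroxide, `[Li+].[OH-]`  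
Why: Saponification of an ethyl ester; aryl benzyl and methyl ethers are inert to hydroxide, and no acid strong enough to cleave a benzyl ether is used.

**Step 6**  
Reactants: 8 2-[2,5-bis(benzyloxy)-3,4-dimethoxyphenyl]acetic acid; 9 (4S)-4-benzyl-1,3-oxazolidin-2-one  
Product: 11 (4S)-4-benzyl-3-{2-[2,5-bis(benzyloxy)-3,4-dimethoxyphenyl]acetyl}-1,3-oxazolidin-2-one, via mixed pivalic anhydride 10 (not isolated)  
Conditions: t-BuCOCl, Et3N, THF, −20 °C; then LiCl, 9, −20 °C to rt  
Reagents that add atoms: none  
Why: N-acylation of an oxazolidinone through a mixed anhydride; the oxazolidinone attacks the unhindered arylacetyl carbonyl rather than the pivaloyl carbonyl.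

**Step 7**  
Reactants: 11 (4S)-4-benzyl-3-{2-[2,5-bis(benzyloxy)-3,4-dimethoxyphenyl]acetyl}-1,3-oxazolidin-2-one; 12 allyl iodide  
Product: 14 (4S)-4-benzyl-3-{(2S)-2-[2,5-bis(benzyloxy)-3,4-dimethoxyphenyl]pent-4-enoyl}-1,3-oxazolidin-2-one, via sodium enolate 13 (not isolated)  
Conditions: NaN(SiMe3)2 (1.05 equiv), THF, −78 °C; 12 (3 equiv), −78 to −45 °C; AcOH quench at −78 °C  
Reagents that add atoms: none  
Why: Evans asymmetric alkylation; the chelated (Z)-enolate 13 is shielded on one face by the benzyl group of the (4S)-auxiliary, so 12 enters from the other face, which for an aryl group on the enolate carbon corresponds to (2S). The cold acidic quench keeps the acidic benzylic α-hydrogen from exchanging, and any minor diastereomer is removed by chromatography or crystallisation.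

**Step 8**  
Reactants: 14 (4S)-4-benzyl-3-{(2S)-2-[2,5-bis(benzyloxy)-3,4-dimethoxyphenyl]pent-4-enoyl}-1,3-oxazolidin-2-one  
Product: 15 (2S)-2-[2,5-bis(benzyloxy)-3,4-dimethoxyphenyl]pent-4-en-1-ol  
Conditions: LiBH4, MeOH (1 equiv), Et2O, 0 °C  
Reagents that add atoms: none  
Why: Reductive removal of the auxiliary; borohydride attacks the exocyclic imide carbonyl, giving the primary alcohol and returning 9. The weakly basic medium at 0 °C should not enolise the stereocentre, whose descriptor stays S.

**Step 9**  
Reactants: 15 (2S)-2-[2,5-bis(benzyloxy)-3,4-dimethoxyphenyl]pent-4-en-1-ol  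
Product: 16 (2S)-2-[2,5-bis(benzyloxy)-3,4-dimethoxyphenyl]pent-4-en-1-yl methanesulfonate  
Conditions: MsCl, Et3N, CH2Cl2, 0 °C  
Reagents that add atoms: methanesulfonyl chloride, `CS(=O)(=O)Cl`  
Why: Sulfonylation of a primary alcohol; the mesylate is installed here because the two remaining steps before its use are neutral.

**Step 10**  
Reactants: 17 dimethyl squarate; 18 vinyl bromide  
Product: 21 4-ethenyl-2,3,4-trimethoxycyclobut-2-en-1-one, via vinyllithium 19 (not isolated), via lithium alkoxide 20 (not isolated)  
Conditions: 18, t-BuLi (2 equiv), Et2O, −78 °C; then 17, THF, −78 °C; then MeOTf, −78 to 0 °C  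
Reagents that add atoms: methyl trifluoromethanesulfonate, `COS(=O)(=O)C(F)(F)F`  
Why: Bromine–lithium exchange, then 1,2-addition of the organolithium to one carbonyl group of the squaric ester at low temperature, the normal mode for these diones. The tertiary lithium alkoxide is O-methylated in the flask by the powerful methylating agent.

**Step 11**  
Reactants: 16 (2S)-2-[2,5-bis(benzyloxy)-3,4-dimethoxyphenyl]pent-4-en-1-yl methanesulfonate; 21 4-ethenyl-2,3,4-trimethoxycyclobut-2-en-1-one  
Product: 22 4-{(1E,4S)-4-[2,5-bis(benzyloxy)-3,4-dimethoxyphenyl]-5-[(methanesulfonyl)oxy]pent-1-en-1-yl}-2,3,4-trimethoxycyclobut-2-en-1-one  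
Conditions: 21 (3 equiv), second-generation Hoveyda–Grubbs catalyst RuCl2(H2IMes)(=CH-C6H4-2-OiPr) (5–10 mol %), CH2Cl2, 40 °C, argon sweep  
Reagents that add atoms: none  
Why: Olefin cross metathesis between an unhindered terminal alkene and a vinyl group on a fully substituted carbon; the hindered partner does not dimerise, so it is used in excess, and its bulk should enforce the E geometry. The tetrasubstituted push–pull double bond of the four-membered ring should not engage the carbene, and 40 °C is well below the ring-opening temperature of 21 and 22.

**Step 12**  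
Reactants: 22 4-{(1E,4S)-4-[2,5-bis(benzyloxy)-3,4-dimethoxyphenyl]-5-[(methanesulfonyl)oxy]pent-1-en-1-yl}-2,3,4-trimethoxycyclobut-2-en-1-one  
Product: 26 (3S)-3-[2,5-bis(benzyloxy)-3,4-dimethoxyphenyl]-6,7,8-trimethoxychroman, via dienylketene 23 (not isolated), via cyclohexadienone 24 (not isolated), via phenol mesylate 25 (not isolated)  
Conditions: PhMe (0.01 M, degassed), 110 °C; then Cs2CO3 (2 equiv), DMF added, 60 °C, argon  
Reagents that add atoms: none  
Why: Heating opens the cyclobutenone by conrotatory 4π electrocyclic cleavage of its C1–C4 bond; the π-donating 4-methoxy group turns outward and the alkenyl group inward (torquoselectivity), so in dienylketene 23 the ketene carbon and the far alkene carbon are within bonding distance. Disrotatory 6π electrocyclisation joins these two carbons (C4a–C8a) to give cyclohexadienone 24, and enolisation delivers phenol 25; ring A is thus closed by a pericyclic 6π process in which the ketene oxygen becomes O1 and the three methoxy groups are already on C8, C7 and C6. The closest known reaction type is the thermal ring expansion of 4-alkenyl- and 4-aryl-4-alkoxy (or 4-hydroxy) cyclobutenones from squaric esters to polyoxygenated phenols and hydroquinones. Once the cyclobutenone is consumed, Cs2CO3 turns 25 into its caesium phenoxide, which displaces the primary mesylate in a 6-exo-tet intramolecular Williamson etherification, forming O1–C2 and ring C. No stereocentre is made: the sp3 carbon of 24 is lost on aromatisation, the configuration at ring carbon C4 of 22 is erased in 23, and C3 is not a reacting centre, so (3S) is carried through. The step needs torquoselectivity, which the alkoxy group on C4 secures (a ketene with the alkenyl group outward can only reclose), and cyclisation of the ketene in preference to capture by a nucleophile, which high dilution in toluene and the absence of base during heating secure. It also needs the mesylate to outlast the heating, which is why the medium is neutral and non-polar and the base is added only afterwards, and O-alkylation to beat elimination, for which the six-membered transition state and the weakly basic phenoxide speak.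

**Step 13**  
Reactants: 26 (3S)-3-[2,5-bis(benzyloxy)-3,4-dimethoxyphenyl]-6,7,8-trimethoxychroman  
Product: 27 (3S)-3-(2,5-dihydroxy-3,4-dimethoxyphenyl)-6,7,8-trimethoxychroman  
Conditions: H2 (1 atm), Pd/C (10 %), EtOAc, rt  
Reagents that add atoms: none  
Why: Hydrogenolysis of two aryl benzyl ethers; the chroman C–O bonds are not benzylic and the methyl ethers are inert. The air-sensitive hydroquinone is filtered under argon and used at once.

**Step 14**  
Reactants: 27 (3S)-3-(2,5-dihydroxy-3,4-dimethoxyphenyl)-6,7,8-trimethoxychroman  
Product: 28 abruquinone B, 2,3-dimethoxy-5-[(3S)-6,7,8-trimethoxychroman-3-yl]-1,4-benzoquinone  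
Conditions: Ag2O, MgSO4, Et2O, rt, dark  
Reagents that add atoms: none  
Why: Oxidation of a hydroquinone to the para-quinone by a mild neutral oxidant; ring A has no free phenol and should not react, and the absence of base protects the C3–H next to the quinone.

## Compound list

```
1 | 2,3-dimethoxyphenol | COc1cccc(O)c1OC | starting material
2 | 2,3-dimethoxy-1,4-benzoquinone | COC1=C(OC)C(=O)C=CC1=O | intermediate
3 | 2,3-dimethoxybenzene-1,4-diol | COc1c(O)ccc(O)c1OC | intermediate
4 | 1,4-bis(benzyloxy)-2,3-dimethoxybenzene | COc1c(OCc2ccccc2)ccc(OCc2ccccc2)c1OC | intermediate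
5 | 1,4-bis(benzyloxy)-5-bromo-2,3-dimethoxybenzene | COc1c(OC)c(OCc2ccccc2)cc(Br)c1OCc1ccccc1 | intermediate
6 | (2-ethoxy-2-oxoethyl)zinc bromide | CCOC(=O)C[Zn]Br | starting material
7 | ethyl 2-[2,5-bis(benzyloxy)-3,4-dimethoxyphenyl]acetate | CCOC(=O)Cc1cc(OCc2ccccc2)c(OC)c(OC)c1OCc1ccccc1 | intermediate
8 | 2-[2,5-bis(benzyloxy)-3,4-dimethoxyphenyl]acetic acid | OC(=O)Cc1cc(OCc2ccccc2)c(OC)c(OC)c1OCc1ccccc1 | intermediate
9 | (4S)-4-benzyl-1,3-oxazolidin-2-one | O=C1N[C@@H](Cc2ccccc2)CO1 | starting material
10 | 2-[2,5-bis(benzyloxy)-3,4-dimethoxyphenyl]acetic pivalic anhydride | CC(C)(C)C(=O)OC(=O)Cc1cc(OCc2ccccc2)c(OC)c(OC)c1OCc1ccccc1 | intermediate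
11 | (4S)-4-benzyl-3-{2-[2,5-bis(benzyloxy)-3,4-dimethoxyphenyl]acetyl}-1,3-oxazolidin-2-one | O=C(Cc1cc(OCc2ccccc2)c(OC)c(OC)c1OCc1ccccc1)N1[C@@H](Cc2ccccc2)COC1=O | intermediate
12 | allyl iodide (3-iodoprop-1-ene) | C=CCI | starting material
13 | sodium (Z)-enolate of 11 | [Na+].[O-]/C(=C\c1cc(OCc2ccccc2)c(OC)c(OC)c1OCc1ccccc1)N1[C@@H](Cc2ccccc2)COC1=O | intermediate
14 | (4S)-4-benzyl-3-{(2S)-2-[2,5-bis(benzyloxy)-3,4-dimethoxyphenyl]pent-4-enoyl}-1,3-oxazolidin-2-one | C=CC[C@@H](c1cc(OCc2ccccc2)c(OC)c(OC)c1OCc1ccccc1)C(=O)N1[C@@H](Cc2ccccc2)COC1=O | intermediate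
15 | (2S)-2-[2,5-bis(benzyloxy)-3,4-dimethoxyphenyl]pent-4-en-1-ol | C=CC[C@@H](c1cc(OCc2ccccc2)c(OC)c(OC)c1OCc1ccccc1)CO | intermediate
16 | (2S)-2-[2,5-bis(benzyloxy)-3,4-dimethoxyphenyl]pent-4-en-1-yl methanesulfonate | C=CC[C@@H](c1cc(OCc2ccccc2)c(OC)c(OC)c1OCc1ccccc1)COS(C)(=O)=O | intermediate
17 | dimethyl squarate (3,4-dimethoxycyclobut-3-ene-1,2-dione) | COC1=C(OC)C(=O)C1=O | starting material
18 | vinyl bromide | C=CBr | starting material
19 | vinyllithium | [Li]C=C | intermediate
20 | lithium 1-ethenyl-2,3-dimethoxy-4-oxocyclobut-2-en-1-olate | [Li+].[O-]C1(C=C)C(OC)=C(OC)C1=O | intermediate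
21 | 4-ethenyl-2,3,4-trimethoxycyclobut-2-en-1-one (racemic) | COC1=C(OC)C(OC)(C=C)C1=O | intermediate
22 | 4-{(1E,4S)-4-[2,5-bis(benzyloxy)-3,4-dimethoxyphenyl]-5-[(methanesulfonyl)oxy]pent-1-en-1-yl}-2,3,4-trimethoxycyclobut-2-en-1-one (either configuration at ring C4) | COC1=C(OC)C(OC)(/C=C/C[C@@H](c2cc(OCc3ccccc3)c(OC)c(OC)c2OCc2ccccc2)COS(C)(=O)=O)C1=O | intermediate
23 | (3Z,5E,8S)-8-[2,5-bis(benzyloxy)-3,4-dimethoxyphenyl]-9-[(methanesulfonyl)oxy]-2,3,4-trimethoxynona-1,3,5-trien-1-one | O=C=C(OC)/C(OC)=C(OC)\C=C\C[C@@H](c1cc(OCc2ccccc2)c(OC)c(OC)c1OCc1ccccc1)COS(C)(=O)=O | intermediate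
24 | 6-{(2S)-2-[2,5-bis(benzyloxy)-3,4-dimethoxyphenyl]-3-[(methanesulfonyl)oxy]propyl}-2,3,4-trimethoxycyclohexa-2,4-dien-1-one | COC1=C(OC)C(OC)=CC(C[C@@H](c2cc(OCc3ccccc3)c(OC)c(OC)c2OCc2ccccc2)COS(C)(=O)=O)C1=O | intermediate
25 | (2S)-2-[2,5-bis(benzyloxy)-3,4-dimethoxyphenyl]-3-(2-hydroxy-3,4,5-trimethoxyphenyl)propyl methanesulfonate | COc1cc(C[C@@H](c2cc(OCc3ccccc3)c(OC)c(OC)c2OCc2ccccc2)COS(C)(=O)=O)c(O)c(OC)c1OC | intermediate
26 | (3S)-3-[2,5-bis(benzyloxy)-3,4-dimethoxyphenyl]-6,7,8-trimethoxychroman | COc1c(OC)c(OCc2ccccc2)cc([C@H]2COc3c(cc(OC)c(OC)c3OC)C2)c1OCc1ccccc1 | intermediate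
27 | (3S)-3-(2,5-dihydroxy-3,4-dimethoxyphenyl)-6,7,8-trimethoxychroman | COc1c(OC)c(O)c([C@H]2COc3c(cc(OC)c(OC)c3OC)C2)cc1O | intermediate
28 | abruquinone B, 2,3-dimethoxy-5-[(3S)-6,7,8-trimethoxychroman-3-yl]-1,4-benzoquinone | COC1=C(OC)C(=O)C([C@H]2COc3c(cc(OC)c(OC)c3OC)C2)=CC1=O | target
```

## Step count and least certain steps

Total: 14 steps. Longest linear sequence: 13 steps (steps 1–9 and 11–14, from phenol 1); step 10 is a one-step branch from dimethyl squarate 17.

**Step 12 (key step).** The most likely failure is loss of the sulfonate during the heating period. The ortho-benzyloxy oxygen of ring B is placed to displace it through a five-membered oxonium ion, followed by debenzylation, and the β-hydrogen is benzylic, so elimination can also set in once base is present. Lesser risks are capture of the ketene by adventitious water and air oxidation of the electron-rich phenoxide. The fallback keeps the benzannulation but closes ring C in a separate dehydrative step, so that no leaving group is present during heating; it sets out from alcohol 15 and rejoins the route at 26. Cross metathesis of 15 with 21 (catalyst as in step 11; the free hydroxyl is tolerated) would give the hydroxy cyclobutenone 4-{(1E,4S)-4-[2,5-bis(benzyloxy)-3,4-dimethoxyphenyl]-5-hydroxypent-1-en-1-yl}-2,3,4-trimethoxycyclobut-2-en-1-one F1. Thermolysis of F1 in dilute toluene at 110 °C would give the phenol alcohol (2S)-2-[2,5-bis(benzyloxy)-3,4-dimethoxyphenyl]-3-(2-hydroxy-3,4,5-trimethoxyphenyl)propan-1-ol F2, since the unimolecular 6π closure should outrun capture of the ketene by the remote hydroxyl. Mitsunobu etherification of F2 (PPh3, diisopropyl azodicarboxylate, THF, 0 °C to rt) then closes ring C to 26.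

**Step 11.** Turnover at the vinyl group on the fully substituted ring carbon may be slow, so that self-metathesis of 16 dominates. Chelation of the propagating carbene by the ring carbonyl, or migration of the terminal double bond of 16, would lower the conversion further. The fallback forms the alkene–ring bond by organolithium addition instead; it sets out from 15 and rejoins the route at 22. Silylation of 15 (t-BuMe2SiCl, imidazole, DMF) would give the silyl ether tert-butyl{[(2S)-2-[2,5-bis(benzyloxy)-3,4-dimethoxyphenyl]pent-4-en-1-yl]oxy}dimethylsilane F3. Lemieux–Johnson cleavage of F3 (OsO4 cat., NaIO4, 2,6-lutidine, dioxane/H2O; chosen over ozone because of the electron-rich arene) would give the aldehyde (3S)-3-[2,5-bis(benzyloxy)-3,4-dimethoxyphenyl]-4-[(tert-butyldimethylsilyl)oxy]butanal F4. Takai olefination of F4 with CrCl2 and CHI3 in THF would give the E-alkenyl iodide tert-butyl{[(2S,4E)-2-[2,5-bis(benzyloxy)-3,4-dimethoxyphenyl]-5-iodopent-4-en-1-yl]oxy}dimethylsilane F5. Iodine–lithium exchange of F5 with t-BuLi in Et2O at −78 °C, addition to 17 and quenching with MeOTf would give the silylated cyclobutenone 4-{(1E,4S)-4-[2,5-bis(benzyloxy)-3,4-dimethoxyphenyl]-5-[(tert-butyldimethylsilyl)oxy]pent-1-en-1-yl}-2,3,4-trimethoxycyclobut-2-en-1-one F6. Buffered desilylation of F6 with Bu4NF and AcOH in THF would give alcohol F1, the compound described under step 12, and mesylation (MsCl, Et3N, CH2Cl2, 0 °C) would give 22.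

**Step 7.** The new centre carries a hydrogen that is both benzylic and α to the imide, so configuration can be eroded by proton exchange with unreacted enolate or during work-up. The imide enolate can also fragment if the temperature rises, and the bulky ortho-benzyloxy group may lower facial discrimination. The fallback sets the centre by catalytic conjugate addition, where no enolisable benzylic carbonyl compound is formed under base; it sets out from bromide 5 and rejoins the route at 15. Bromine–lithium exchange of 5 (n-BuLi, THF, −78 °C), then B(OiPr)3 and aqueous acid, would give the boronic acid [2,5-bis(benzyloxy)-3,4-dimethoxyphenyl]boronic acid F7. Hayashi–Miyaura addition of F7 to furan-2(5H)-one (Rh(acac)(C2H4)2, (S)-BINAP, dioxane/H2O, 100 °C) is expected to give the lactone (4S)-4-[2,5-bis(benzyloxy)-3,4-dimethoxyphenyl]oxolan-2-one F8. The S sense of F8 is assigned by analogy with cyclic enones and would have to be confirmed. Reduction of F8 with iBu2AlH in CH2Cl2 at −78 °C would give the lactol (4S)-4-[2,5-bis(benzyloxy)-3,4-dimethoxyphenyl]oxolan-2-ol F9. Wittig methylenation of F9 with excess Ph3P=CH2 (from Ph3PCH3Br and KOtBu, THF) would give 15.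

**Step 10.** O-Methylation of the hindered tertiary lithium alkoxide in the flask may be incomplete, and the excess methylating agent can start polymerisation of THF; conjugate addition–elimination at the vinylogous ester would waste 17. The fallback separates addition and methylation; it sets out from 17 and rejoins the route at 21. Addition of vinylmagnesium bromide to 17 (THF, −78 °C, NH4Cl quench) would give the hydroxy cyclobutenone 4-ethenyl-4-hydroxy-2,3-dimethoxycyclobut-2-en-1-one F10, which is isolated. Purdie methylation of F10 (MeI, Ag2O, K2CO3, MeCN, rt) then gives 21.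

## Further compounds

```
F1 | step 12 | 4-{(1E,4S)-4-[2,5-bis(benzyloxy)-3,4-dimethoxyphenyl]-5-hydroxypent-1-en-1-yl}-2,3,4-trimethoxycyclobut-2-en-1-one | COC1=C(OC)C(OC)(/C=C/C[C@@H](c2cc(OCc3ccccc3)c(OC)c(OC)c2OCc2ccccc2)CO)C1=O
F2 | step 12 | (2S)-2-[2,5-bis(benzyloxy)-3,4-dimethoxyphenyl]-3-(2-hydroxy-3,4,5-trimethoxyphenyl)propan-1-ol | COc1cc(C[C@@H](c2cc(OCc3ccccc3)c(OC)c(OC)c2OCc2ccccc2)CO)c(O)c(OC)c1OC
F3 | step 11 | tert-butyl{[(2S)-2-[2,5-bis(benzyloxy)-3,4-dimethoxyphenyl]pent-4-en-1-yl]oxy}dimethylsilane | C=CC[C@@H](c1cc(OCc2ccccc2)c(OC)c(OC)c1OCc1ccccc1)CO[Si](C)(C)C(C)(C)C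
F4 | step 11 | (3S)-3-[2,5-bis(benzyloxy)-3,4-dimethoxyphenyl]-4-[(tert-butyldimethylsilyl)oxy]butanal | O=CC[C@@H](c1cc(OCc2ccccc2)c(OC)c(OC)c1OCc1ccccc1)CO[Si](C)(C)C(C)(C)C
F5 | step 11 | tert-butyl{[(2S,4E)-2-[2,5-bis(benzyloxy)-3,4-dimethoxyphenyl]-5-iodopent-4-en-1-yl]oxy}dimethylsilane | I/C=C/C[C@@H](c1cc(OCc2ccccc2)c(OC)c(OC)c1OCc1ccccc1)CO[Si](C)(C)C(C)(C)C
F6 | step 11 | 4-{(1E,4S)-4-[2,5-bis(benzyloxy)-3,4-dimethoxyphenyl]-5-[(tert-butyldimethylsilyl)oxy]pent-1-en-1-yl}-2,3,4-trimethoxycyclobut-2-en-1-one | COC1=C(OC)C(OC)(/C=C/C[C@@H](c2cc(OCc3ccccc3)c(OC)c(OC)c2OCc2ccccc2)CO[Si](C)(C)C(C)(C)C)C1=O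
F7 | step 7 | [2,5-bis(benzyloxy)-3,4-dimethoxyphenyl]boronic acid | OB(O)c1cc(OCc2ccccc2)c(OC)c(OC)c1OCc1ccccc1
F8 | step 7 | (4S)-4-[2,5-bis(benzyloxy)-3,4-dimethoxyphenyl]oxolan-2-one | O=C1C[C@@H](c2cc(OCc3ccccc3)c(OC)c(OC)c2OCc2ccccc2)CO1
F9 | step 7 | (4S)-4-[2,5-bis(benzyloxy)-3,4-dimethoxyphenyl]oxolan-2-ol | OC1C[C@@H](c2cc(OCc3ccccc3)c(OC)c(OC)c2OCc2ccccc2)CO1
F10 | step 10 | 4-ethenyl-4-hydroxy-2,3-dimethoxycyclobut-2-en-1-one | COC1=C(OC)C(O)(C=C)C1=O
A1 | alternative 1 | 6,7,8-trimethoxy-2H-chromene | COc1cc2C=CCOc2c(OC)c1OC
A2 | alternative 1 | 2,3-dimethoxy-1,4-benzoquinone | COC1=C(OC)C(=O)C=CC1=O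
A3 | alternative 1 | (6aS,11aS)-8-hydroxy-2,3,4,9,10-pentamethoxypterocarpan | COc1cc2[C@H]3Oc4c(OC)c(OC)c(O)cc4[C@H]3COc2c(OC)c1OC
A4 | alternative 2 | 4,4,5,5-tetramethyl-2-vinyl-1,3,2-dioxaborolane | C=CB1OC(C)(C)C(C)(C)O1
A5 | alternative 2 | 2-(methoxymethoxy)-3,4,5-trimethoxyphenyl trifluoromethanesulfonate | COCOc1c(OS(=O)(=O)C(F)(F)F)cc(OC)c(OC)c1OC
A6 | alternative 2 | 2-{(1S)-1-[2,5-bis(benzyloxy)-3,4-dimethoxyphenyl]-2-[2-(methoxymethoxy)-3,4,5-trimethoxyphenyl]ethyl}-4,4,5,5-tetramethyl-1,3,2-dioxaborolane | COCOc1c(C[C@H](B2OC(C)(C)C(C)(C)O2)c2cc(OCc3ccccc3)c(OC)c(OC)c2OCc2ccccc2)cc(OC)c(OC)c1OC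
A7 | alternative 3 | 4-hydroxy-2,3-dimethoxy-4-{1-[(3S)-6,7,8-trimethoxychroman-3-yl]ethenyl}cyclobut-2-en-1-one | COC1=C(OC)C(O)(C(=C)[C@H]2COc3c(cc(OC)c(OC)c3OC)C2)C1=O
A8 | alternative 3 | (3S)-3-(2,5-dihydroxy-3,4-dimethoxyphenyl)-6,7,8-trimethoxychroman | COc1c(OC)c(O)c([C@H]2COc3c(cc(OC)c(OC)c3OC)C2)cc1O
```
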